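The numbers of this flask are those of an exercise.

I have a charge of solid substrate that reaches the coupling partner by way of solution, and what I want first is how much of that charge gets there.

solid substrate 0.050 M; coupling partner 0.200 M; time 25 min

    solid product ⇌ target, rate k1*(cs1 - [target]) while solid is left; crystals form when [target] > cs1 (cs1 = 18 mM, k1 = 0.157 s⁻¹)
    dissolved substrate + coupling partner → target (k2 = 0.00988 L mol⁻¹ s⁻¹)
    2 dissolved substrate → side product (k3 = 0.213 L mol⁻¹ s⁻¹)
    2 solid substrate → homo dimer (k4 = 0.368 L mol⁻¹ s⁻¹)
    solid substrate ⇌ dissolved substrate, rate k5*(cs5 - [dissolved substrate]) while solid is left; crystals form when [dissolved substrate] > cs5 (cs5 = 16 mM, k5 = 0.00237 s⁻¹)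
    target ⇌ isomer of the product (K6 = 2.31, k6 = 9.51 × 10⁻⁴ s⁻¹)

- amount of target and solid product together at 25 min, in percent of the solid substrate charged
- concentration of dissolved substrate in solution at 25 min, in percent of saturation

- percent here means solid substrate units held: one side product or homo dimer counts as two
- what is said of target includes solid product
- where a step has two of a species, its rate is k times that concentration squared, and two are used at each turn
- solid substrate, solid product is a solid; its amount is given per volume of the solution
- at the start none of the solid substrate is in solution
- dissolved substrate means what is dissolved; the solid is not counted in it
- run time (flask): 25 min

At the bench I reckon that a suspension feeds its solution at dissolution coefficient times solubility. By that rule of thumb, this flask has its charge in solution after 22.0 min, which is shorter than the run. But the solid also dimerises, and by that step alone its first half-life is 27.2 s, far shorter than the dissolving time. The ratio of the two times, 48.5, compares the dimer rate with the feed at the full charge, at that moment only; the dimer rate goes with the square of the solid, so the ratio falls as the solid falls.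

The border is the solid level at which the two rates are equal, the square root of feed over twice the dimer constant: 7.18 mM, well below the charge. While dimerisation brings the solid down to that level, the feed delivers about one such level. Of the like amount still solid there, I give dissolving half, so my first answer is 10.8 mM.

I go round once more. The solution is not empty: I let it hold half of that first answer on average, which cuts the feed. The border goes as the square root of the feed, so it drops to 5.85 mM, and the same count gives 8.77 mM. This I call the escape amount: what dissolves before the solid has gone. In this flask it is 17.5 % of the charge, and my hand stops there.

The forecast gives 5.2 % for y and 1.6 % for sat, holding that “the solid is gone in about 5 min with only about 9 mM (under a fifth of the charge) ever dissolved”. The simulation gives 5.38 % and 1.66 %.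

This flask ends with 81.0 % as homo dimer, so 19.0 % of the charge escaped, against my 17.5 %. With dimerisation struck out, y rises from 5.38 % to 18.2 %, far from the forecast; this is the largest single effect, yet it recovers 14 % of what is missing. In a neighbour flask charged with 0.020 M of solid substrate, the same escape amount is 43.9 % of its charge, and its 58.3 % of homo dimer leaves 41.7 % escaped.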